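## Retrosynthetic overview

1. Target ⇐ global hydrogenolysis of its hepta-O-benzyl ether (five phenols and both benzylic hydroxyls carried as benzyl ethers).
2. The 12-membered diolide is the only ring formed (both benzene rings are bought). It is closed by palladium-catalysed carbonylative macrolactonisation of the ring B aryl bromide onto the C-2 hydroxyl of the ring A side chain, with retention.
3. The seco bromo alcohol ⇐ Mitsunobu esterification of a ring A benzoic acid with the ring B (1R,2S)-1-benzyloxypropan-2-ol, with inversion to the (1R,2R) unit.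
4. Both (1R,2S)-β-benzyloxy alcohols ⇐ metal-free asymmetric anti-oxy-benzyloxylation of (E)-propenyl bromoarenes. Ring A uses a new chiral-aryl-iodide-catalysed Prévost-type acetoxy-benzyloxylation; ring B uses Shi epoxidation followed by benzylic alcoholysis.
5. Both (E)-propenyl bromoarenes ⇐ 3,5-dihydroxy-4-methoxybenzaldehyde by benzylation, mono- or dibromination and Julia–Kocienski olefination (ring B: one bromine is then exchanged for benzyloxy).

Assumption: 3,5-dihydroxy-4-methoxybenzaldehyde is taken as commercially available.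
Assumption: ArI* = (R,R)-2,2'-[(2-iodo-1,3-phenylene)bis(oxy)]bis(N-mesitylpropanamide), C[C@@H](Oc1cccc(O[C@H](C)C(=O)Nc2c(C)cc(C)cc2C)c1I)C(=O)Nc1c(C)cc(C)cc1C; it is assumed to select the alkene face that gives the (1R,2S) product of step 4, otherwise its (S,S)-antipode is used.

## Route

Step 1
Reactants: 1 3,5-dihydroxy-4-methoxybenzaldehyde
Product: 2 3,5-bis(benzyloxy)-4-methoxybenzaldehyde
Conditions: BnBr (2.4 equiv), K2CO3, DMF, 60 °C
Reagents that add atoms: benzyl bromide, BrCc1ccccc1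
Why: Williamson ether synthesis on both phenols, so that every O-protecting group in the route is a benzyl ether removed together at the end.

Step 2
Reactants: 2 3,5-bis(benzyloxy)-4-methoxybenzaldehyde
Product: 3 3,5-bis(benzyloxy)-2-bromo-4-methoxybenzaldehyde
Conditions: NBS (1.05 equiv), MeCN, 0 °C to rt, dark
Reagents that add atoms: N-bromosuccinimide, O=C1CCC(=O)N1Br
Why: Electrophilic aromatic bromination at one of the two equivalent positions ortho/para to the benzyloxy groups, as for 3,4,5-trialkoxybenzaldehydes; the bromine is the masked carboxyl of ring A.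

Step 3
Reactants: 3 3,5-bis(benzyloxy)-2-bromo-4-methoxybenzaldehyde
Product: 4 1,3-bis(benzyloxy)-4-bromo-2-methoxy-5-[(E)-prop-1-en-1-yl]benzene
Conditions: 5-(ethylsulfonyl)-1-phenyl-1H-tetrazole, KN(SiMe3)2, DME, −60 °C to rt
Reagents that add atoms: 5-(ethylsulfonyl)-1-phenyl-1H-tetrazole, CCS(=O)(=O)c1nnnn1-c1ccccc1
Why: Julia–Kocienski olefination, which is (E)-selective with aryl aldehydes and tolerates the aryl bromide.

Step 4
Reactants: 4 1,3-bis(benzyloxy)-4-bromo-2-methoxy-5-[(E)-prop-1-en-1-yl]benzene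
Product: 7 (1R,2S)-1-(benzyloxy)-1-[3,5-bis(benzyloxy)-2-bromo-4-methoxyphenyl]propan-2-ol, via dioxolanylium cation 5 (not isolated), via acetate 6 (not isolated)
Conditions: ArI* (15 mol %), mCPBA (1.3 equiv), AcOH (5 equiv), TfOH (20 mol %), 4 Å MS, CH2Cl2, −40 °C; then BnOH (6 equiv), −40 to 0 °C; then K2CO3, MeOH, rt
Reagents that add atoms: benzyl alcohol, OCc1ccccc1; acetic acid, CC(=O)O
Why: Proposed new method: mCPBA oxidises ArI* to its trivalent diacetate, which activates one face of the (E)-alkene; acetate adds anti at the benzylic carbon and its carbonyl oxygen then displaces the aryl-iodanyl group at C-2, giving the trans-(4S,5S)-dioxolanylium 5 with both stereocentres set by the catalyst (no ortho carbonyl or ortho oxygen competes as internal nucleophile); benzyl alcohol, added only after 5 has formed, first adds reversibly at the cationic carbon and then opens the p-methoxyaryl-stabilised benzylic C–O bond with inversion, as in the orthoester-to-1,2-trans-glycoside pathway of acyl-assisted glycosylation, so the acetyl necessarily stays on O-2 in erythro acetate 6 and methanolysis gives 7; the closest known reaction type is the chiral aryl-iodide Prévost/Woodward diacetoxylation of styrenes, where acetate or water and not an alcohol is the second nucleophile.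

Step 5
Reactants: 7 (1R,2S)-1-(benzyloxy)-1-[3,5-bis(benzyloxy)-2-bromo-4-methoxyphenyl]propan-2-ol
Product: 8 {[(1R,2S)-1-(benzyloxy)-1-[3,5-bis(benzyloxy)-2-bromo-4-methoxyphenyl]propan-2-yl]oxy}triethylsilane
Conditions: Et3SiCl, imidazole, DMF, 0 °C to rt
Reagents that add atoms: chlorotriethylsilane, CC[Si](Cl)(CC)CC
Why: Standard silylation of a secondary alcohol; the silyl ether stops the hydroxyl from lactonising onto the carboxyl made in step 6 and is the only non-benzyl protecting group.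

Step 6
Reactants: 8 {[(1R,2S)-1-(benzyloxy)-1-[3,5-bis(benzyloxy)-2-bromo-4-methoxyphenyl]propan-2-yl]oxy}triethylsilane
Product: 10 2,4-bis(benzyloxy)-6-[(1R,2S)-1-(benzyloxy)-2-(triethylsilyloxy)propyl]-3-methoxybenzoic acid, via aryllithium 9 (not isolated)
Conditions: n-BuLi (1.1 equiv), THF, −78 °C; CO2; then 1 M HCl to pH 3, 0 °C
Reagents that add atoms: carbon dioxide, O=C=O
Why: Bromine–lithium exchange followed by carboxylation; exchange at −78 °C is much faster than any benzylic deprotonation and both side-chain oxygens are capped, so no lactone or phthalide can form.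

Step 7
Reactants: 2 3,5-bis(benzyloxy)-4-methoxybenzaldehyde
Product: 11 3,5-bis(benzyloxy)-2,6-dibromo-4-methoxybenzaldehyde
Conditions: NBS (2.5 equiv), DMF, 50 °C, dark
Reagents that add atoms: N-bromosuccinimide, O=C1CCC(=O)N1Br
Why: Twofold electrophilic aromatic bromination of both activated positions; one bromine becomes the extra ring B oxygen and the other the masked carboxyl.

Step 8
Reactants: 11 3,5-bis(benzyloxy)-2,6-dibromo-4-methoxybenzaldehyde
Product: 12 1,3-bis(benzyloxy)-4,6-dibromo-2-methoxy-5-[(E)-prop-1-en-1-yl]benzene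
Conditions: 5-(ethylsulfonyl)-1-phenyl-1H-tetrazole, KN(SiMe3)2, DME, −60 °C to rt
Reagents that add atoms: 5-(ethylsulfonyl)-1-phenyl-1H-tetrazole, CCS(=O)(=O)c1nnnn1-c1ccccc1
Why: Julia–Kocienski olefination; the two ortho bromines make the (E)-isomer strongly preferred.

Step 9
Reactants: 12 1,3-bis(benzyloxy)-4,6-dibromo-2-methoxy-5-[(E)-prop-1-en-1-yl]benzene
Product: 15 2,4-bis(benzyloxy)-5-bromo-3-methoxy-6-[(E)-prop-1-en-1-yl]phenol, via aryllithium 13 (not isolated), via lithium aryltrimethoxyborate 14 (not isolated)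
Conditions: n-BuLi (1.05 equiv), THF, −78 °C; B(OMe)3, −78 °C to rt; then AcOH, 30% H2O2, 0 °C
Reagents that add atoms: hydrogen peroxide, OO
Why: Mono bromine–lithium exchange of the C2-symmetric dibromide (either bromine gives the same product), borylation and oxidative C–B to C–O migration; the alkene is inert to hydrogen peroxide.

Step 10
Reactants: 15 2,4-bis(benzyloxy)-5-bromo-3-methoxy-6-[(E)-prop-1-en-1-yl]phenol
Product: 16 1,2,4-tris(benzyloxy)-5-bromo-3-methoxy-6-[(E)-prop-1-en-1-yl]benzene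
Conditions: BnBr, K2CO3, DMF, 60 °C
Reagents that add atoms: benzyl bromide, BrCc1ccccc1
Why: Williamson ether synthesis; capping the new phenol prevents its cyclisation onto the epoxide of step 11.

Step 11
Reactants: 16 1,2,4-tris(benzyloxy)-5-bromo-3-methoxy-6-[(E)-prop-1-en-1-yl]benzene
Product: 17 (2S,3S)-2-methyl-3-[2,3,5-tris(benzyloxy)-6-bromo-4-methoxyphenyl]oxirane
Conditions: L-fructose-derived enantiomer of the Shi ketone (30 mol %), KHSO5 (as 2KHSO5·KHSO4·K2SO4), K2CO3, Bu4NHSO4, MeCN–CH2(OMe)2/aq. Na2B4O7 buffer pH 10.5, 0 °C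
Reagents that add atoms: potassium peroxymonosulfate, [K+].[O-]S(=O)(=O)OO
Why: Shi epoxidation; the chiral dioxirane reacts with trans-disubstituted alkenes through the spiro transition state, the D-fructose ketone giving (R,R)-epoxides of trans-β-methylstyrenes and its enantiomer therefore the (S,S)-epoxide, and the basic medium leaves the acid-sensitive epoxide intact.

Step 12
Reactants: 17 (2S,3S)-2-methyl-3-[2,3,5-tris(benzyloxy)-6-bromo-4-methoxyphenyl]oxirane
Product: 18 (1R,2S)-1-(benzyloxy)-1-[2,3,5-tris(benzyloxy)-6-bromo-4-methoxyphenyl]propan-2-ol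
Conditions: BnOH (5 equiv), BF3·OEt2 (10 mol %), CH2Cl2, −40 °C
Reagents that add atoms: benzyl alcohol, OCc1ccccc1
Why: Lewis-acid-catalysed epoxide alcoholysis at the cation-stabilised benzylic carbon with inversion (C-1 S to R, C-2 untouched), which installs the benzylic O-benzyl group directly.

Step 13
Reactants: 10 2,4-bis(benzyloxy)-6-[(1R,2S)-1-(benzyloxy)-2-(triethylsilyloxy)propyl]-3-methoxybenzoic acid; 18 (1R,2S)-1-(benzyloxy)-1-[2,3,5-tris(benzyloxy)-6-bromo-4-methoxyphenyl]propan-2-ol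
Product: 19 (1R,2R)-1-(benzyloxy)-1-[2,3,5-tris(benzyloxy)-6-bromo-4-methoxyphenyl]propan-2-yl 2,4-bis(benzyloxy)-6-[(1R,2S)-1-(benzyloxy)-2-(triethylsilyloxy)propyl]-3-methoxybenzoate
Conditions: PPh3, DIAD, toluene, 0 °C to rt
Reagents that add atoms: none
Why: Mitsunobu esterification; the carboxylate of 10 displaces the C-2 oxyphosphonium of 18 by SN2 with inversion (S to R), giving the (1R,2R) ring B unit, and a 2,6-disubstituted benzoic acid that is a poor acyl donor is a good nucleophile here.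

Step 14
Reactants: 19 (1R,2R)-1-(benzyloxy)-1-[2,3,5-tris(benzyloxy)-6-bromo-4-methoxyphenyl]propan-2-yl 2,4-bis(benzyloxy)-6-[(1R,2S)-1-(benzyloxy)-2-(triethylsilyloxy)propyl]-3-methoxybenzoate
Product: 20 (1R,2R)-1-(benzyloxy)-1-[2,3,5-tris(benzyloxy)-6-bromo-4-methoxyphenyl]propan-2-yl 2,4-bis(benzyloxy)-6-[(1R,2S)-1-(benzyloxy)-2-hydroxypropyl]-3-methoxybenzoate
Conditions: HF·pyridine, pyridine, THF, 0 °C
Reagents that add atoms: none
Why: Fluoride-mediated desilylation under buffered, non-basic conditions, so the freed hydroxyl does not translactonise onto the hindered benzoate.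

Step 15
Reactants: 20 (1R,2R)-1-(benzyloxy)-1-[2,3,5-tris(benzyloxy)-6-bromo-4-methoxyphenyl]propan-2-yl 2,4-bis(benzyloxy)-6-[(1R,2S)-1-(benzyloxy)-2-hydroxypropyl]-3-methoxybenzoate
Product: 21 hepta-O-benzyl diolide (the target with its five phenolic and two benzylic hydroxyls as benzyl ethers; ring B unit 1R,2R; ring A unit 1R,2S)
Conditions: Pd(OAc)2 (10 mol %), Xantphos (12 mol %), CO (1 atm), Et3N, toluene, 100 °C, 2 mM (syringe-pump addition)
Reagents that add atoms: carbon monoxide, [C-]#[O+]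
Why: Carbonylative macrolactonisation (palladium-catalysed alkoxycarbonylation); oxidative addition of the ring B aryl bromide to zerovalent palladium, CO insertion and capture of the acyl-palladium by the ring A side-chain C-2 hydroxyl close the 12-membered ring with retention (C-2 stays S), and no free carboxylic acid ever sits next to a free side-chain hydroxyl.

Step 16
Reactants: 21 hepta-O-benzyl diolide
Product: 22 CNP0086623.4 (target)
Conditions: H2 (1 atm), Pd(OH)2/C, EtOAc–MeOH, rt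
Reagents that add atoms: none
Why: Hydrogenolysis of all seven benzyl ethers under neutral conditions; both lactone C–O bonds are on non-benzylic carbons and survive, no stereocentre is touched, and the base-sensitive free benzylic hydroxyls appear only in this last step.

## Compound list

1 | 3,5-dihydroxy-4-methoxybenzaldehyde | COc1c(O)cc(C=O)cc1O | starting material
2 | 3,5-bis(benzyloxy)-4-methoxybenzaldehyde | COc1c(OCc2ccccc2)cc(C=O)cc1OCc1ccccc1 | intermediate
3 | 3,5-bis(benzyloxy)-2-bromo-4-methoxybenzaldehyde | COc1c(OCc2ccccc2)cc(C=O)c(Br)c1OCc1ccccc1 | intermediate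
4 | 1,3-bis(benzyloxy)-4-bromo-2-methoxy-5-[(E)-prop-1-en-1-yl]benzene | C/C=C/c1cc(OCc2ccccc2)c(OC)c(OCc2ccccc2)c1Br | intermediate
5 | (4S,5S)-4-[3,5-bis(benzyloxy)-2-bromo-4-methoxyphenyl]-2,5-dimethyl-1,3-dioxolan-2-ylium, acetate ion pair (formed in the flask, not isolated) | CC1=[O+][C@@H](c2cc(OCc3ccccc3)c(OC)c(OCc3ccccc3)c2Br)[C@H](C)O1 | intermediate
6 | (1R,2S)-1-(benzyloxy)-1-[3,5-bis(benzyloxy)-2-bromo-4-methoxyphenyl]propan-2-yl acetate (formed in the flask, not isolated) | C[C@H](OC(C)=O)[C@H](OCc1ccccc1)c1cc(OCc2ccccc2)c(OC)c(OCc2ccccc2)c1Br | intermediate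
7 | (1R,2S)-1-(benzyloxy)-1-[3,5-bis(benzyloxy)-2-bromo-4-methoxyphenyl]propan-2-ol | C[C@H](O)[C@H](OCc1ccccc1)c1cc(OCc2ccccc2)c(OC)c(OCc2ccccc2)c1Br | intermediate
8 | {[(1R,2S)-1-(benzyloxy)-1-[3,5-bis(benzyloxy)-2-bromo-4-methoxyphenyl]propan-2-yl]oxy}triethylsilane | C[C@H](O[Si](CC)(CC)CC)[C@H](OCc1ccccc1)c1cc(OCc2ccccc2)c(OC)c(OCc2ccccc2)c1Br | intermediate
9 | aryllithium from 8, bromine replaced by lithium (formed in the flask, not isolated) | C[C@H](O[Si](CC)(CC)CC)[C@H](OCc1ccccc1)c1cc(OCc2ccccc2)c(OC)c(OCc2ccccc2)c1[Li] | intermediate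
10 | 2,4-bis(benzyloxy)-6-[(1R,2S)-1-(benzyloxy)-2-(triethylsilyloxy)propyl]-3-methoxybenzoic acid | C[C@H](O[Si](CC)(CC)CC)[C@H](OCc1ccccc1)c1cc(OCc2ccccc2)c(OC)c(OCc2ccccc2)c1C(=O)O | intermediate
11 | 3,5-bis(benzyloxy)-2,6-dibromo-4-methoxybenzaldehyde | COc1c(OCc2ccccc2)c(Br)c(C=O)c(Br)c1OCc1ccccc1 | intermediate
12 | 1,3-bis(benzyloxy)-4,6-dibromo-2-methoxy-5-[(E)-prop-1-en-1-yl]benzene | C/C=C/c1c(Br)c(OCc2ccccc2)c(OC)c(OCc2ccccc2)c1Br | intermediate
13 | aryllithium from 12, one bromine replaced by lithium (formed in the flask, not isolated) | C/C=C/c1c([Li])c(OCc2ccccc2)c(OC)c(OCc2ccccc2)c1Br | intermediate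
14 | lithium {2,4-bis(benzyloxy)-5-bromo-3-methoxy-6-[(E)-prop-1-en-1-yl]phenyl}trimethoxyborate (formed in the flask, not isolated) | C/C=C/c1c(Br)c(OCc2ccccc2)c(OC)c(OCc2ccccc2)c1[B-](OC)(OC)OC.[Li+] | intermediate
15 | 2,4-bis(benzyloxy)-5-bromo-3-methoxy-6-[(E)-prop-1-en-1-yl]phenol | C/C=C/c1c(O)c(OCc2ccccc2)c(OC)c(OCc2ccccc2)c1Br | intermediate
16 | 1,2,4-tris(benzyloxy)-5-bromo-3-methoxy-6-[(E)-prop-1-en-1-yl]benzene | C/C=C/c1c(OCc2ccccc2)c(OCc2ccccc2)c(OC)c(OCc2ccccc2)c1Br | intermediate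
17 | (2S,3S)-2-methyl-3-[2,3,5-tris(benzyloxy)-6-bromo-4-methoxyphenyl]oxirane | C[C@@H]1O[C@H]1c1c(OCc2ccccc2)c(OCc2ccccc2)c(OC)c(OCc2ccccc2)c1Br | intermediate
18 | (1R,2S)-1-(benzyloxy)-1-[2,3,5-tris(benzyloxy)-6-bromo-4-methoxyphenyl]propan-2-ol | C[C@H](O)[C@H](OCc1ccccc1)c1c(OCc2ccccc2)c(OCc2ccccc2)c(OC)c(OCc2ccccc2)c1Br | intermediate
19 | (1R,2R)-1-(benzyloxy)-1-[2,3,5-tris(benzyloxy)-6-bromo-4-methoxyphenyl]propan-2-yl 2,4-bis(benzyloxy)-6-[(1R,2S)-1-(benzyloxy)-2-(triethylsilyloxy)propyl]-3-methoxybenzoate | C[C@H](O[Si](CC)(CC)CC)[C@H](OCc1ccccc1)c1cc(OCc2ccccc2)c(OC)c(OCc2ccccc2)c1C(=O)O[C@H](C)[C@H](OCc1ccccc1)c1c(OCc2ccccc2)c(OCc2ccccc2)c(OC)c(OCc2ccccc2)c1Br | intermediate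
20 | (1R,2R)-1-(benzyloxy)-1-[2,3,5-tris(benzyloxy)-6-bromo-4-methoxyphenyl]propan-2-yl 2,4-bis(benzyloxy)-6-[(1R,2S)-1-(benzyloxy)-2-hydroxypropyl]-3-methoxybenzoate | C[C@H](O)[C@H](OCc1ccccc1)c1cc(OCc2ccccc2)c(OC)c(OCc2ccccc2)c1C(=O)O[C@H](C)[C@H](OCc1ccccc1)c1c(OCc2ccccc2)c(OCc2ccccc2)c(OC)c(OCc2ccccc2)c1Br | intermediate
21 | hepta-O-benzyl diolide: 12-membered macrodiolide of the target with the five phenolic and the two benzylic hydroxyls as benzyl ethers; ring B unit (1R,2R), ring A unit (1R,2S) | COc1c(OCc3ccccc3)cc2c(c1OCc1ccccc1)C(=O)O[C@H](C)[C@H](OCc1ccccc1)c1c(OCc3ccccc3)c(OCc3ccccc3)c(OC)c(OCc3ccccc3)c1C(=O)O[C@@H](C)[C@@H]2OCc1ccccc1 | intermediate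
22 | CNP0086623.4: 12-membered diolide in which the 4,6-dihydroxy-5-methoxybenzoate (ring A, side chain (R)-CH(OH)-(S)-CH(CH3)O) and the 3,4,6-trihydroxy-5-methoxybenzoate (ring B, side chain (R)-CH(OH)-(R)-CH(CH3)O) each esterify the CH(CH3)O of the other unit | COc1c(O)cc2c(c1O)C(=O)O[C@H](C)[C@H](O)c1c(O)c(O)c(OC)c(O)c1C(=O)O[C@@H](C)[C@@H]2O | target

## Step count and risk

Total steps: 16. Longest linear sequence: 11 (steps 1, 7, 8, 9, 10, 11, 12, 13, 14, 15, 16).

Steps most likely to fail: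

Step 4 (the proposed new reaction). Possible failures are background epoxidation of the electron-rich alkene by mCPBA (loss of ee), capture of the dioxolanylium by adventitious water (syn hydroxy acetate), and benzyl alcohol stopping at the orthoester stage. Fallback with known chemistry: setting out from 4, Shi epoxidation with the L-fructose-derived ketone and KHSO5 gives (2S,3S)-2-methyl-3-[3,5-bis(benzyloxy)-2-bromo-4-methoxyphenyl]oxirane F1. BF3·OEt2-catalysed opening of F1 with benzyl alcohol at the benzylic carbon (inversion) comes back to the route at 7. This is the sequence used for ring B in steps 11 and 12.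

Step 13 (Mitsunobu on a β-branched secondary alcohol next to an electron-rich aryl group). Possible failures are slow activation, elimination, or participation by the aryl ring or its ortho benzyloxy oxygen. Fallback that avoids substitution at C-2: setting out from 18 and 10, Dess–Martin oxidation of 18 gives (1R)-1-(benzyloxy)-1-[2,3,5-tris(benzyloxy)-6-bromo-4-methoxyphenyl]propan-2-one F2. Reduction of F2 with (S)-2-methyl-CBS-oxazaborolidine and BH3·SMe2 under reagent control gives (1R,2R)-1-(benzyloxy)-1-[2,3,5-tris(benzyloxy)-6-bromo-4-methoxyphenyl]propan-2-ol F3. Acid 10 is converted with 1-chloro-N,N,2-trimethylprop-1-en-1-amine into 2,4-bis(benzyloxy)-6-[(1R,2S)-1-(benzyloxy)-2-(triethylsilyloxy)propyl]-3-methoxybenzoyl chloride F4, which acylates the lithium alkoxide of F3 (LiN(SiMe3)2, THF) with retention. This comes back to the route at 19.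

Step 15 (carbonylative macrolactonisation of a hindered, electron-rich aryl bromide to a 12-membered ring). Possible failures are slow oxidative addition, protodebromination and oligomerisation. Fallback that separates carbonylation from ring closure: setting out from 19, intermolecular hydroxycarbonylation (Pd(OAc)2, Xantphos, CO, H2O, Et3N) gives 2,4,5-tris(benzyloxy)-6-[(1R,2R)-1-(benzyloxy)-2-({2,4-bis(benzyloxy)-6-[(1R,2S)-1-(benzyloxy)-2-(triethylsilyloxy)propyl]-3-methoxybenzoyl}oxy)propyl]-3-methoxybenzoic acid F5. HF·pyridine then gives the seco hydroxy acid 2,4,5-tris(benzyloxy)-6-[(1R,2R)-1-(benzyloxy)-2-({2,4-bis(benzyloxy)-6-[(1R,2S)-1-(benzyloxy)-2-hydroxypropyl]-3-methoxybenzoyl}oxy)propyl]-3-methoxybenzoic acid F6. Shiina macrolactonisation of F6 (2-methyl-6-nitrobenzoic anhydride, DMAP, high dilution; retention at the carbinol) comes back to the route at 21.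

Further compounds

F1 | step 4 | (2S,3S)-2-methyl-3-[3,5-bis(benzyloxy)-2-bromo-4-methoxyphenyl]oxirane | C[C@@H]1O[C@H]1c1cc(OCc2ccccc2)c(OC)c(OCc2ccccc2)c1Br
F2 | step 13 | (1R)-1-(benzyloxy)-1-[2,3,5-tris(benzyloxy)-6-bromo-4-methoxyphenyl]propan-2-one | CC(=O)[C@H](OCc1ccccc1)c1c(OCc2ccccc2)c(OCc2ccccc2)c(OC)c(OCc2ccccc2)c1Br
F3 | step 13 | (1R,2R)-1-(benzyloxy)-1-[2,3,5-tris(benzyloxy)-6-bromo-4-methoxyphenyl]propan-2-ol | C[C@@H](O)[C@H](OCc1ccccc1)c1c(OCc2ccccc2)c(OCc2ccccc2)c(OC)c(OCc2ccccc2)c1Br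
F4 | step 13 | 2,4-bis(benzyloxy)-6-[(1R,2S)-1-(benzyloxy)-2-(triethylsilyloxy)propyl]-3-methoxybenzoyl chloride | C[C@H](O[Si](CC)(CC)CC)[C@H](OCc1ccccc1)c1cc(OCc2ccccc2)c(OC)c(OCc2ccccc2)c1C(Cl)=O
F5 | step 15 | 2,4,5-tris(benzyloxy)-6-[(1R,2R)-1-(benzyloxy)-2-({2,4-bis(benzyloxy)-6-[(1R,2S)-1-(benzyloxy)-2-(triethylsilyloxy)propyl]-3-methoxybenzoyl}oxy)propyl]-3-methoxybenzoic acid | C[C@H](O[Si](CC)(CC)CC)[C@H](OCc1ccccc1)c1cc(OCc2ccccc2)c(OC)c(OCc2ccccc2)c1C(=O)O[C@H](C)[C@H](OCc1ccccc1)c1c(OCc2ccccc2)c(OCc2ccccc2)c(OC)c(OCc2ccccc2)c1C(=O)O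
F6 | step 15 | 2,4,5-tris(benzyloxy)-6-[(1R,2R)-1-(benzyloxy)-2-({2,4-bis(benzyloxy)-6-[(1R,2S)-1-(benzyloxy)-2-hydroxypropyl]-3-methoxybenzoyl}oxy)propyl]-3-methoxybenzoic acid | C[C@H](O)[C@H](OCc1ccccc1)c1cc(OCc2ccccc2)c(OC)c(OCc2ccccc2)c1C(=O)O[C@H](C)[C@H](OCc1ccccc1)c1c(OCc2ccccc2)c(OCc2ccccc2)c(OC)c(OCc2ccccc2)c1C(=O)O
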